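## Structural features

The target is a fucophlorethol-type nonamer of phloroglucinol without any stereocentre: nine benzene rings (A, B, B', C, D, E, E', F, F') are joined by five diaryl ether bonds and three biaryl bonds and carry 22 free phenols. Ring A (3,5-dihydroxyphenyl) is bound through oxygen to B-1; ring B has OH at B-2 and B-6, H at B-3, the ether oxygen to C-1 at B-4 and the C–C bond to ring B' at B-5; ring C has OH at C-2 and C-6 and its C-4 oxygen goes to D-1; ring D has OH at D-4 and ether oxygens at D-2 and D-6 that go to E-1 and F-1; rings E and F have OH at positions 2, 4 and 6 and the C–C bond to E' or F' at position 5; B', E' and F' are 2,4,6-trihydroxyphenyl rings. Every ether carbon of rings B to F (B-1, C-1, D-1, E-1, F-1) lies between two oxygen-bearing carbons, and D-1 lies between two aryloxy groups, so all five ethers are di-ortho-substituted on one side. The three biaryl bonds are tetra-ortho-oxygenated, but each ends in a C2v-symmetric trihydroxyphenyl ring, so no axis is stereogenic and no configuration has to be set. The free polyphenol is sensitive to air and base, and all rings are electron-rich enough to be over-oxidized or attacked by electrophiles, so all phenols except the two of ring B are carried as methyl ethers to the last step. The real difficulty is the crowded region of ring B, where the axis B-5–B'-1 stands directly beside the ether B-4–O–C-1, so that whichever of these two bonds is made second must be made next to a bulky neighbour; the 1,2,3-tris(aryloxy) ring D comes second. The key step exploits two features: B-3 and B-5 are exchanged by the local mirror plane through B-1 and B-4 as long as B-2 and B-6 carry the same group, so a ring B with both of these oxygens as free OH has only one kind of C–H bond, ortho to one hydroxyl and para to the other; and ring B' is an unsubstituted C-linked phloroglucinol, i.e. 1,3,5-trimethoxybenzene with its single kind of C–H bond.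

## Logic of the disconnections

24 ⇒ 23: the 20 O–CH3 bonds are cut. Methyl ethers are the only phenol protection that survives every earlier step (base at 120 °C, peracid, copper, hydrogenation, oxidative coupling). The forward step must cleave all of them without touching the five diaryl ethers.

23 ⇒ 22 + 1 (key disconnection): the bond B-5–B'-1 is cut, with neither carbon functionalized beforehand. Making this axis last removes the conflict between the axis and the neighbouring ether B-4–O–C-1, because the ether can then be made at an unhindered carbon. It also removes every regiochemical question, since B-3 and B-5 are homotopic in 22 and mono-arylation can give only one compound. The precursor 22 is a pure polyether whose only free hydroxyl groups are those at B-2 and B-6. The forward step demands that the oxidant act only on ring B and that 1 outcompete all other arene nucleophiles.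

22 ⇒ 21 ⇒ 19 + 20: the two benzyl–O bonds at B-2 and B-6 and then the bond A-1–O are cut. The benzyl ethers are the only hydrogenolysable groups and reveal exactly the two hydroxyl groups of ring B; ring A is attached last because its C–H positions are as nucleophilic as those of 1. The forward coupling must tolerate a phenol flanked by two alkoxy groups.

19 ⇒ 17 ⇒ 14 + 16 (16 ⇒ 15 ⇒ 11): the oxygen at B-1 is traced back to a formyl group, and the bond B-4–O is cut para to it. The formyl group activates the fluoride for substitution by the hindered phenoxide and is afterwards exchanged for the B-1 oxygen, so one building block delivers a whole phloroglucinol-plus-oxygen ring. The forward steps demand a clean aryl migration in the peracid step without oxidation of the other rings.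

14 ⇒ 12 ⇒ 10 + 11: the same logic one ring further in; the bond C-4–O(D-1) is cut para to a formyl group that becomes the C-1 oxygen. The gain is that the most hindered phenol of the route (D-1, between two aryloxy groups) reacts at a carbon flanked only by hydrogen.

10 ⇒ 8 ⇒ two molecules of 5 + 6: the bonds D-2–O and D-6–O are cut together, using the mirror symmetry of ring D and its two identical arms. D-4 is already a methyl ether, so the D-1 oxygen that arises from the formyl group is the only free phenol. The forward step demands two substitutions ortho to one formyl group.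

5 ⇒ 3 ⇒ 2 ⇒ two molecules of 1: the oxygen at E-1 is traced back to a formyl group, and the bond E-5–E'-1 is cut as a dehydrodimerization. Compound 2 has four homotopic C–H positions, so a single functionalization can only give one product, and one batch of 5 serves both arms. The demand is to stop at monofunctionalization.

## Other disconnections considered

Alternative 1: the route that comes to mind first cuts all five aryl–O bonds as copper-mediated Ullmann couplings of aryl bromides with 2,6-dioxygenated phenols and all three axes as Suzuki–Miyaura couplings of brominated rings with the boronic acid of ring B'. Its key step would be the double Ullmann coupling of 5 with the dibromide A1 to give the tris(aryloxy) ring D as A2. In A1 each bromide is flanked by an oxygen substituent and sits on an electron-rich ring, and the phenoxide partner is itself di-ortho-substituted, so oxidative addition and C–O formation are both slowed and reductive loss of bromine becomes competitive. The ring B axis would either precede the B-4 ether, whose bromide then lies beside a perpendicular trimethoxyphenyl ring, or follow it, which needs a bromide placed selectively among many equally activated C–H positions. Each bond also needs its own halogenation step. The chosen plan uses fluoride displacement para or ortho to a formyl group for four of the five ethers and needs no halogenation for any axis.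

Alternative 2: ring D could be made at the quinone oxidation level, cutting D-2–O and D-6–O as a twofold addition–elimination of 5 on a 2,6-dihalogenated p-benzoquinone to give the bis(aryloxy)quinone A3, followed by reduction to the hydroquinone A4. The phenoxide of 5 is a 4-methoxyphenolate and a strong one-electron donor, while the quinone is an oxidant, so electron transfer should compete with addition. A4 then has two free phenols of which the wrong one (D-4, flanked by hydrogen) is the more accessible, which costs protection steps. In the chosen plan D-4 is a methyl ether from the start and the D-1 oxygen appears alone.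

Alternative 3: all three axes could be cut at once, with a threefold oxidative arylation of the hexaphlorethol tetraphenol A5 by 1 as the key step. On rings E and F the free OH at position 4 has two equivalent ortho positions, and the first arylation leaves the second open, so over-arylation cannot be excluded by the substitution pattern. Three phenolic rings reacting independently would also give a statistical set of partly arylated products. A5 further needs a differentially protected 2,6-dimethoxyhydroquinone unit, whereas 2 delivers both arm axes in one step from 1. Only ring B, where the step removes a real steric conflict, is arylated late in the chosen plan.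

Key step: step 14

Assumptions and abbreviations: 6 and 11 are taken as catalogue compounds. HMB-O stands for (2,2',4,4',6,6'-hexamethoxy-[1,1'-biphenyl]-3-yl)oxy. DO stands for 4-methoxy-2,6-bis(HMB-O)phenoxy, i.e. ring D with both arms, bound through the D-1 oxygen.

## Route

Step 1
Reactants: 1 1,3,5-trimethoxybenzene (two molecules)
Product: 2 2,2',4,4',6,6'-hexamethoxy-1,1'-biphenyl
Conditions: FeCl3 (2.2 equiv), CH2Cl2/MeNO2, 0 °C; MeOH quench
Reagents that add atoms: none
Why: Oxidative dehydrodimerization (Scholl-type arene–arene coupling): one-electron oxidation of 1 gives a radical cation that is attacked by a second molecule of 1 at its only kind of C–H position, and further oxidation with loss of two protons gives the biaryl that later serves as both the E–E' and the F–F' unit.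

Step 2
Reactants: 2 2,2',4,4',6,6'-hexamethoxy-1,1'-biphenyl
Product: 3 2,2',4,4',6,6'-hexamethoxy-[1,1'-biphenyl]-3-carbaldehyde
Conditions: POCl3 (1.05 equiv), DMF, 0 → 60 °C; then H2O
Reagents that add atoms: N,N-dimethylformamide (CN(C)C=O), water (O)
Why: Vilsmeier–Haack formylation; the four free positions of 2 are homotopic, so only one monoaldehyde is possible, and the first iminium ion stays cationic until work-up, which should slow a second attack by the cationic reagent; unreacted 2 can be recycled.

Step 3
Reactants: 3 2,2',4,4',6,6'-hexamethoxy-[1,1'-biphenyl]-3-carbaldehyde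
Product: 5 2,2',4,4',6,6'-hexamethoxy-[1,1'-biphenyl]-3-ol, via biaryl formate 4 (not isolated)
Conditions: mCPBA, CH2Cl2, 0 °C; then MeOH, Et3N (cat.), rt
Reagents that add atoms: 3-chloroperbenzoic acid (OOC(=O)c1cccc(Cl)c1)
Why: Dakin-type sequence (Baeyer–Villiger oxidation of an aryl aldehyde, then methanolysis of the formate): the di-ortho-methoxylated aryl group migrates far better than hydrogen, so the formyl carbon is exchanged for the E-1 oxygen.

Step 4
Reactants: 5 2,2',4,4',6,6'-hexamethoxy-[1,1'-biphenyl]-3-ol (two molecules), 6 2,6-difluoro-4-methoxybenzaldehyde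
Product: 8 4-methoxy-2,6-bis(HMB-O)benzaldehyde, via monoether 7 (not isolated)
Conditions: 5 (2.2 equiv), K2CO3, DMSO, 120 °C, argon
Reagents that add atoms: none
Why: Twofold nucleophilic aromatic substitution (SNAr): both fluorides are ortho to the formyl group, which stabilizes each Meisenheimer intermediate, and fluoride is small enough to be displaced by the di-ortho-substituted phenoxide; the second substitution is slower because the first aryloxy group is a donor, hence the temperature.

Step 5
Reactants: 8 4-methoxy-2,6-bis(HMB-O)benzaldehyde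
Product: 10 4-methoxy-2,6-bis(HMB-O)phenol, via ring D formate 9 (not isolated)
Conditions: mCPBA, CH2Cl2, 0 °C; then MeOH, Et3N (cat.), rt
Reagents that add atoms: 3-chloroperbenzoic acid (OOC(=O)c1cccc(Cl)c1)
Why: Dakin-type sequence as in step 3; the 2,4,6-trioxygenated ring D migrates readily, which places the D-1 oxygen between the two aryloxy groups as the only free phenol.

Step 6
Reactants: 10 4-methoxy-2,6-bis(HMB-O)phenol, 11 4-fluoro-2,6-dimethoxybenzaldehyde
Product: 12 4-(DO)-2,6-dimethoxybenzaldehyde
Conditions: 11 (1.5 equiv), Cs2CO3, DMSO, 110 °C, argon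
Reagents that add atoms: none
Why: SNAr para to the formyl group; the two methoxy groups of 11 are meta to the fluoride and do not deactivate it, and the carbon attacked is flanked only by hydrogen, so even the doubly aryloxy-flanked phenoxide of 10 can approach.

Step 7
Reactants: 12 4-(DO)-2,6-dimethoxybenzaldehyde
Product: 14 4-(DO)-2,6-dimethoxyphenol, via ring C formate 13 (not isolated)
Conditions: mCPBA (1.1 equiv), CH2Cl2, 0 °C; then MeOH, Et3N (cat.), rt
Reagents that add atoms: 3-chloroperbenzoic acid (OOC(=O)c1cccc(Cl)c1)
Why: Dakin-type sequence as in step 3; peracid addition to the aldehyde and aryl migration should be faster than any attack on the ether-only rings at 0 °C with a small excess of oxidant.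

Step 8
Reactants: 11 4-fluoro-2,6-dimethoxybenzaldehyde
Product: 15 4-fluoro-2,6-dihydroxybenzaldehyde
Conditions: BBr3 (2.5 equiv), CH2Cl2, −78 °C → rt; then H2O
Reagents that add atoms: none
Why: Lewis acid cleavage of the two aryl methyl ethers ortho to a carbonyl group: boron binds the formyl oxygen and the neighbouring methoxy oxygens, bromide removes both methyl groups, and the aryl fluoride is inert to the reagent.

Step 9
Reactants: 15 4-fluoro-2,6-dihydroxybenzaldehyde
Product: 16 2,6-bis(benzyloxy)-4-fluorobenzaldehyde
Conditions: BnBr (2.5 equiv), K2CO3, DMF, 60 °C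
Reagents that add atoms: benzyl bromide (BrCc1ccccc1)
Why: Twofold Williamson ether synthesis; the two benzyl ethers mark the oxygens of ring B (B-2 and B-6) that are to be freed together before the key step, which keeps ring B symmetric about the B-1/B-4 axis.

Step 10
Reactants: 14 4-(DO)-2,6-dimethoxyphenol, 16 2,6-bis(benzyloxy)-4-fluorobenzaldehyde
Product: 17 2,6-bis(benzyloxy)-4-[4-(DO)-2,6-dimethoxyphenoxy]benzaldehyde
Conditions: 16 (1.5 equiv), Cs2CO3, DMSO, 110 °C, argon
Reagents that add atoms: none
Why: SNAr para to the formyl group as in step 6; because ring B carries no aryl group yet, the ether B-4–O–C-1 is formed at a carbon flanked only by hydrogen.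

Step 11
Reactants: 17 2,6-bis(benzyloxy)-4-[4-(DO)-2,6-dimethoxyphenoxy]benzaldehyde
Product: 19 2,6-bis(benzyloxy)-4-[4-(DO)-2,6-dimethoxyphenoxy]phenol, via ring B formate 18 (not isolated)
Conditions: mCPBA (1.1 equiv), CH2Cl2, 0 °C; then MeOH, Et3N (cat.), rt
Reagents that add atoms: 3-chloroperbenzoic acid (OOC(=O)c1cccc(Cl)c1)
Why: Dakin-type sequence as in step 3; it turns the activating formyl group into the B-1 oxygen, and the benzyl ethers are inert to the peracid.

Step 12
Reactants: 19 2,6-bis(benzyloxy)-4-[4-(DO)-2,6-dimethoxyphenoxy]phenol, 20 1-bromo-3,5-dimethoxybenzene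
Product: 21 1,3-bis(benzyloxy)-5-[4-(DO)-2,6-dimethoxyphenoxy]-2-(3,5-dimethoxyphenoxy)benzene
Conditions: 20 (2 equiv), CuI (10 mol %), picolinic acid (20 mol %), K3PO4, DMSO, 90 °C
Reagents that add atoms: none
Why: Ullmann-type diaryl ether coupling; the bromide of 20 has no ortho substituent, and the picolinate-ligated copper catalyst is the system of choice for di-ortho-substituted phenols, so only the phenol side of this one coupling is hindered.

Step 13
Reactants: 21 1,3-bis(benzyloxy)-5-[4-(DO)-2,6-dimethoxyphenoxy]-2-(3,5-dimethoxyphenoxy)benzene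
Product: 22 5-[4-(DO)-2,6-dimethoxyphenoxy]-2-(3,5-dimethoxyphenoxy)benzene-1,3-diol
Conditions: H2 (1 atm), palladium on carbon (10 % Pd), EtOAc/MeOH, rt; work-up under argon
Reagents that add atoms: none
Why: Hydrogenolysis of the only two benzyl ethers; methyl and diaryl ethers are inert, so exactly the two hydroxyl groups at B-2 and B-6 are set free and ring B becomes a symmetric 2-aryloxyresorcinol.

Step 14
Reactants: 22 5-[4-(DO)-2,6-dimethoxyphenoxy]-2-(3,5-dimethoxyphenoxy)benzene-1,3-diol, 1 1,3,5-trimethoxybenzene
Product: 23 5-[4-(DO)-2,6-dimethoxyphenoxy]-2-(3,5-dimethoxyphenoxy)-4-(2,4,6-trimethoxyphenyl)benzene-1,3-diol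
Conditions: 1 (5 equiv), FeCl3 (10 mol %), t-BuOOt-Bu (1.5 equiv), (CF3)2CHOH/CH2Cl2, rt, argon
Reagents that add atoms: none
Why: This is an iron-catalysed oxidative phenol–arene cross-coupling (cross-dehydrogenative C–H/C–H coupling) in a fluoroalcohol, a known reaction type for electron-rich phenols with arenes such as 1 as the partner. One of the two equivalent O–H groups of 22 (B-2 or B-6) binds FeCl3 as a phenolate, and tert-butoxyl radicals from the peroxide oxidize this complex to an iron-bound phenoxyl radical with spin density at B-1, B-3 and B-5. B-1 is blocked by its aryloxy group, so the most nucleophilic arene present, 1 in excess, adds at B-5 or at the homotopic B-3, and a second one-electron oxidation with loss of a proton restores both aromatic rings. No ring is closed and no stereocentre is formed, since the new axis carries a C2v-symmetric 2,4,6-trimethoxyphenyl ring and is not stereogenic. Site selectivity is settled by the substrate: B-3 and B-5 of 22 are exchanged by the mirror plane through B-1 and B-4, each is ortho to one hydroxyl group and para to the other, and arylation of either gives the same compound 23. Chemoselectivity against the seven ether-only rings is needed and should follow from inner-sphere oxidation, because only ring B can coordinate to iron, and from the fluoroalcohol, which damps the reactivity of the biaryl product. Cross-coupling over homo-coupling should follow from the excess of 1 and from the crowding around the radical of 22. A second arylation at the remaining position of ring B is limited by stopping before full conversion and recycling 22.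

Step 15
Reactants: 23 5-[4-(DO)-2,6-dimethoxyphenoxy]-2-(3,5-dimethoxyphenoxy)-4-(2,4,6-trimethoxyphenyl)benzene-1,3-diol
Product: 24 CNP0117322.0
Conditions: BBr3 (excess), CH2Cl2, −78 °C → rt; then degassed H2O, argon
Reagents that add atoms: none
Why: Lewis acid cleavage of the 20 aryl methyl ethers: bromide attacks the methyl group of each boron-bound ether, while diaryl ethers have no alkyl carbon to attack and are left intact; the product is isolated under argon by reversed-phase or Sephadex LH-20 chromatography.

## Compound list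

1 | 1,3,5-trimethoxybenzene | COc1cc(OC)cc(OC)c1 | starting material
2 | 2,2',4,4',6,6'-hexamethoxy-1,1'-biphenyl | COc1cc(OC)c(-c2c(OC)cc(OC)cc2OC)c(OC)c1 | intermediate
3 | 2,2',4,4',6,6'-hexamethoxy-[1,1'-biphenyl]-3-carbaldehyde | COc1cc(OC)c(-c2c(OC)cc(OC)cc2OC)c(OC)c1C=O | intermediate
4 | 2,2',4,4',6,6'-hexamethoxy-[1,1'-biphenyl]-3-yl formate | COc1cc(OC)c(-c2c(OC)cc(OC)cc2OC)c(OC)c1OC=O | intermediate
5 | 2,2',4,4',6,6'-hexamethoxy-[1,1'-biphenyl]-3-ol | COc1cc(OC)c(-c2c(OC)cc(OC)cc2OC)c(OC)c1O | intermediate
6 | 2,6-difluoro-4-methoxybenzaldehyde | COc1cc(F)c(C=O)c(F)c1 | starting material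
7 | 2-fluoro-4-methoxy-6-(HMB-O)benzaldehyde | COc1cc(F)c(C=O)c(Oc2c(OC)cc(OC)c(-c3c(OC)cc(OC)cc3OC)c2OC)c1 | intermediate
8 | 4-methoxy-2,6-bis(HMB-O)benzaldehyde | COc1cc(Oc2c(OC)cc(OC)c(-c3c(OC)cc(OC)cc3OC)c2OC)c(C=O)c(Oc2c(OC)cc(OC)c(-c3c(OC)cc(OC)cc3OC)c2OC)c1 | intermediate
9 | 4-methoxy-2,6-bis(HMB-O)phenyl formate | COc1cc(Oc2c(OC)cc(OC)c(-c3c(OC)cc(OC)cc3OC)c2OC)c(OC=O)c(Oc2c(OC)cc(OC)c(-c3c(OC)cc(OC)cc3OC)c2OC)c1 | intermediate
10 | 4-methoxy-2,6-bis(HMB-O)phenol | COc1cc(Oc2c(OC)cc(OC)c(-c3c(OC)cc(OC)cc3OC)c2OC)c(O)c(Oc2c(OC)cc(OC)c(-c3c(OC)cc(OC)cc3OC)c2OC)c1 | intermediate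
11 | 4-fluoro-2,6-dimethoxybenzaldehyde | COc1cc(F)cc(OC)c1C=O | starting material
12 | 4-(DO)-2,6-dimethoxybenzaldehyde | O=Cc1c(OC)cc(Oc2c(Oc3c(OC)cc(OC)c(-c4c(OC)cc(OC)cc4OC)c3OC)cc(OC)cc2Oc2c(OC)cc(OC)c(-c3c(OC)cc(OC)cc3OC)c2OC)cc1OC | intermediate
13 | 4-(DO)-2,6-dimethoxyphenyl formate | O=COc1c(OC)cc(Oc2c(Oc3c(OC)cc(OC)c(-c4c(OC)cc(OC)cc4OC)c3OC)cc(OC)cc2Oc2c(OC)cc(OC)c(-c3c(OC)cc(OC)cc3OC)c2OC)cc1OC | intermediate
14 | 4-(DO)-2,6-dimethoxyphenol | Oc1c(OC)cc(Oc2c(Oc3c(OC)cc(OC)c(-c4c(OC)cc(OC)cc4OC)c3OC)cc(OC)cc2Oc2c(OC)cc(OC)c(-c3c(OC)cc(OC)cc3OC)c2OC)cc1OC | intermediate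
15 | 4-fluoro-2,6-dihydroxybenzaldehyde | O=Cc1c(O)cc(F)cc1O | intermediate
16 | 2,6-bis(benzyloxy)-4-fluorobenzaldehyde | O=Cc1c(OCc2ccccc2)cc(F)cc1OCc1ccccc1 | intermediate
17 | 2,6-bis(benzyloxy)-4-[4-(DO)-2,6-dimethoxyphenoxy]benzaldehyde | O=Cc5c(OCc7ccccc7)cc(Oc1c(OC)cc(Oc2c(Oc3c(OC)cc(OC)c(-c4c(OC)cc(OC)cc4OC)c3OC)cc(OC)cc2Oc2c(OC)cc(OC)c(-c3c(OC)cc(OC)cc3OC)c2OC)cc1OC)cc5OCc6ccccc6 | intermediate
18 | 2,6-bis(benzyloxy)-4-[4-(DO)-2,6-dimethoxyphenoxy]phenyl formate | O=COc5c(OCc7ccccc7)cc(Oc1c(OC)cc(Oc2c(Oc3c(OC)cc(OC)c(-c4c(OC)cc(OC)cc4OC)c3OC)cc(OC)cc2Oc2c(OC)cc(OC)c(-c3c(OC)cc(OC)cc3OC)c2OC)cc1OC)cc5OCc6ccccc6 | intermediate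
19 | 2,6-bis(benzyloxy)-4-[4-(DO)-2,6-dimethoxyphenoxy]phenol | Oc5c(OCc7ccccc7)cc(Oc1c(OC)cc(Oc2c(Oc3c(OC)cc(OC)c(-c4c(OC)cc(OC)cc4OC)c3OC)cc(OC)cc2Oc2c(OC)cc(OC)c(-c3c(OC)cc(OC)cc3OC)c2OC)cc1OC)cc5OCc6ccccc6 | intermediate
20 | 1-bromo-3,5-dimethoxybenzene | COc1cc(Br)cc(OC)c1 | starting material
21 | 1,3-bis(benzyloxy)-5-[4-(DO)-2,6-dimethoxyphenoxy]-2-(3,5-dimethoxyphenoxy)benzene | COc7cc(OC)cc(Oc5c(OCc8ccccc8)cc(Oc1c(OC)cc(Oc2c(Oc3c(OC)cc(OC)c(-c4c(OC)cc(OC)cc4OC)c3OC)cc(OC)cc2Oc2c(OC)cc(OC)c(-c3c(OC)cc(OC)cc3OC)c2OC)cc1OC)cc5OCc6ccccc6)c7 | intermediate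
22 | 5-[4-(DO)-2,6-dimethoxyphenoxy]-2-(3,5-dimethoxyphenoxy)benzene-1,3-diol | COc7cc(OC)cc(Oc5c(O)cc(Oc1c(OC)cc(Oc2c(Oc3c(OC)cc(OC)c(-c4c(OC)cc(OC)cc4OC)c3OC)cc(OC)cc2Oc2c(OC)cc(OC)c(-c3c(OC)cc(OC)cc3OC)c2OC)cc1OC)cc5O)c7 | intermediate
23 | 5-[4-(DO)-2,6-dimethoxyphenoxy]-2-(3,5-dimethoxyphenoxy)-4-(2,4,6-trimethoxyphenyl)benzene-1,3-diol | COc7cc(OC)cc(Oc5c(O)c(-c6c(OC)cc(OC)cc6OC)c(Oc1c(OC)cc(Oc2c(Oc3c(OC)cc(OC)c(-c4c(OC)cc(OC)cc4OC)c3OC)cc(OC)cc2Oc2c(OC)cc(OC)c(-c3c(OC)cc(OC)cc3OC)c2OC)cc1OC)cc5O)c7 | intermediate
24 | CNP0117322.0 (all 22 phenols free; rings and links as described under "Structural features") | Oc1cc(O)cc(Oc2c(O)cc(Oc3c(O)cc(Oc4c(Oc5c(O)cc(O)c(-c6c(O)cc(O)cc6O)c5O)cc(O)cc4Oc4c(O)cc(O)c(-c5c(O)cc(O)cc5O)c4O)cc3O)c(-c3c(O)cc(O)cc3O)c2O)c1 | target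

## Step count and least certain steps

Total: 15 steps. Longest linear sequence: 13 steps (steps 1–7 and 10–15, from 1 to 24); steps 8 and 9 form the side branch to 16.

Step 14 (key step). Most likely failure: loss of chemoselectivity in the oxidation. Rings C and D are p-dialkoxy-type arenes with low oxidation potentials and could be oxidized by outer-sphere electron transfer. The phenoxyl radical could also lose the B-1 aryloxy group towards an o-quinone if water is present, and a second arylation could occur at the remaining position of ring B. Fallback, from 22 back to 23: iodination of the phenolate (I2, 1.0 equiv, NaHCO3, THF/H2O, 0 °C) reacts only on the ring that carries the O− and, because the two free positions of ring B are homotopic, should give the single mono-iodide 5-[4-(DO)-2,6-dimethoxyphenoxy]-2-(3,5-dimethoxyphenoxy)-4-iodobenzene-1,3-diol F1. Suzuki–Miyaura coupling with 2,4,6-trimethoxyphenylboronic acid (Pd(OAc)2, SPhos, K3PO4, toluene/H2O, 100 °C, argon) then returns to 23.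

Step 4. Most likely failure: stalling after the first substitution, because the first aryloxy group and the 4-methoxy group both weaken the activation by the formyl group, with slow degradation of the aldehyde in hot base. Fallback, from 5 back to 8: twofold SNAr on commercial 2,6-difluoro-4-methoxybenzonitrile (K2CO3, DMSO, 100 °C), whose cyano group activates more strongly and is inert to base, gives 4-methoxy-2,6-bis(HMB-O)benzonitrile F2; reduction with i-Bu2AlH (toluene, −78 °C, then aqueous HCl) returns to 8.

Step 7 (the same concern applies to steps 5 and 11). Most likely failure: over-oxidation, i.e. attack of the peracid on the trimethoxyphenyl rings or the p-dialkoxy rings of the hexamer in competition with the Baeyer–Villiger step. Fallback, from 10 back to 14, bringing the C-1 oxygen in already protected so that no oxidant is needed: commercial 4-bromo-2,6-dimethoxyphenol is benzylated (BnBr, K2CO3, DMF) to 2-(benzyloxy)-5-bromo-1,3-dimethoxybenzene F3; copper coupling with 10 (CuI, picolinic acid, K3PO4, DMSO, 100 °C) gives the benzyl ether 2-(benzyloxy)-5-(DO)-1,3-dimethoxybenzene F4; hydrogenolysis (H2, palladium on carbon) returns to 14.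

Step 12. Most likely failure: slow C–O bond formation at the di-ortho-substituted phenoxide, with reductive loss of bromine from 20 taking over. Fallback, from 19 back to 21, by ligand coupling at trivalent iodine instead of copper catalysis: 1-iodo-3,5-dimethoxybenzene is oxidized (mCPBA, TsOH·H2O) and treated with 1 to give (3,5-dimethoxyphenyl)(2,4,6-trimethoxyphenyl)iodonium 4-methylbenzenesulfonate F5; with the potassium phenoxide of 19 (t-BuOK, THF, rt) the less electron-rich 3,5-dimethoxyphenyl group is transferred to oxygen and 21 results.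

Step 15. Most likely failure: incomplete cleavage of the 20 methyl ethers, giving a set of partly methylated products, and air oxidation of the polyphenol during isolation. Fallback, from 23 back to 24 by way of a purifiable derivative: after the BBr3 treatment and aqueous quench the crude polyphenol is acetylated (Ac2O, pyridine) to the docosaacetate of CNP0117322.0 F6, which can be chromatographed on silica; acidic methanolysis (AcCl in degassed MeOH, 0 °C → rt, argon) then sets 24 free.

## Further compounds

F1 | step 14 | 5-[4-(DO)-2,6-dimethoxyphenoxy]-2-(3,5-dimethoxyphenoxy)-4-iodobenzene-1,3-diol | COc7cc(OC)cc(Oc5c(O)c(I)c(Oc1c(OC)cc(Oc2c(Oc3c(OC)cc(OC)c(-c4c(OC)cc(OC)cc4OC)c3OC)cc(OC)cc2Oc2c(OC)cc(OC)c(-c3c(OC)cc(OC)cc3OC)c2OC)cc1OC)cc5O)c7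
F2 | step 4 | 4-methoxy-2,6-bis(HMB-O)benzonitrile | COc1cc(Oc2c(OC)cc(OC)c(-c3c(OC)cc(OC)cc3OC)c2OC)c(C#N)c(Oc2c(OC)cc(OC)c(-c3c(OC)cc(OC)cc3OC)c2OC)c1
F3 | step 7 | 2-(benzyloxy)-5-bromo-1,3-dimethoxybenzene | COc1cc(Br)cc(OC)c1OCc1ccccc1
F4 | step 7 | 2-(benzyloxy)-5-(DO)-1,3-dimethoxybenzene | COc1cc(Oc2c(Oc3c(OC)cc(OC)c(-c4c(OC)cc(OC)cc4OC)c3OC)cc(OC)cc2Oc2c(OC)cc(OC)c(-c3c(OC)cc(OC)cc3OC)c2OC)cc(OC)c1OCc1ccccc1
F5 | step 12 | (3,5-dimethoxyphenyl)(2,4,6-trimethoxyphenyl)iodonium 4-methylbenzenesulfonate | COc1cc(OC)cc([I+]c2c(OC)cc(OC)cc2OC)c1.Cc1ccc(S(=O)(=O)[O-])cc1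
F6 | step 15 | docosaacetate of CNP0117322.0 | CC(=O)Oc1cc(OC(C)=O)cc(Oc2c(OC(C)=O)cc(Oc3c(OC(C)=O)cc(Oc4c(Oc5c(OC(C)=O)cc(OC(C)=O)c(-c6c(OC(C)=O)cc(OC(C)=O)cc6OC(C)=O)c5OC(C)=O)cc(OC(C)=O)cc4Oc4c(OC(C)=O)cc(OC(C)=O)c(-c5c(OC(C)=O)cc(OC(C)=O)cc5OC(C)=O)c4OC(C)=O)cc3OC(C)=O)c(-c3c(OC(C)=O)cc(OC(C)=O)cc3OC(C)=O)c2OC(C)=O)c1
A1 | alternative 1 | 2-(benzyloxy)-1,3-dibromo-5-methoxybenzene | COc1cc(Br)c(OCc2ccccc2)c(Br)c1
A2 | alternative 1 | 2-(benzyloxy)-5-methoxy-1,3-bis(HMB-O)benzene | COc1cc(Oc2c(OC)cc(OC)c(-c3c(OC)cc(OC)cc3OC)c2OC)c(OCc2ccccc2)c(Oc2c(OC)cc(OC)c(-c3c(OC)cc(OC)cc3OC)c2OC)c1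
A3 | alternative 2 | 2,6-bis(HMB-O)-1,4-benzoquinone | O=C1C=C(Oc2c(OC)cc(OC)c(-c3c(OC)cc(OC)cc3OC)c2OC)C(=O)C(Oc2c(OC)cc(OC)c(-c3c(OC)cc(OC)cc3OC)c2OC)=C1
A4 | alternative 2 | 2,6-bis(HMB-O)benzene-1,4-diol | Oc1cc(Oc2c(OC)cc(OC)c(-c3c(OC)cc(OC)cc3OC)c2OC)c(O)c(Oc2c(OC)cc(OC)c(-c3c(OC)cc(OC)cc3OC)c2OC)c1
A5 | alternative 3 | 5-[4-[2,6-bis(4-hydroxy-2,6-dimethoxyphenoxy)-4-methoxyphenoxy]-2,6-dimethoxyphenoxy]-2-(3,5-dimethoxyphenoxy)benzene-1,3-diol | COc7cc(OC)cc(Oc5c(O)cc(Oc1c(OC)cc(Oc2c(Oc3c(OC)cc(O)cc3OC)cc(OC)cc2Oc2c(OC)cc(O)cc2OC)cc1OC)cc5O)c7
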